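Everything rests on cutting the two ring–CH2(prenyl) bonds of the six-membered carbocycle. C6, the only stereocentre (OMe, prenyl), sits between C1=O and C5–OH, and prenylated C4 is also bonded to C5, so each prenylated carbon neighbours an oxygen-bearing ring carbon, whose oxygen can deliver the prenyl group by a [3,3] shift of a 1,1-dimethylallyl ether (O1 to C6, O5 to C4). One operation, a chiral Lewis acid catalysed dearomative Claisen rearrangement followed in the same flask by a thermal one, forms both C–C bonds and the quaternary centre. Its precursor is the achiral aryl ketone 13: a MOM-protected 3-phenylpropanoyl benzene whose OMe carbon is flanked by two reverse-prenyl ethers.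

Key step: step 9

Remark on the chemistry: helihumulone is a tautomeric β-triketone, and 16 and 17 are written in the tautomeric form of the given structure (C1=O, C2 acyl, C3–O, C4 prenyl, C5–O, C6 OMe/prenyl). The facial preference of the ligand cannot be predicted for this new substrate class, so the ligand antipode that gives (R)-C6 is assumed to be identified in a pilot run with both antipodes.

Step 1
Reactants: 1 methyl 3,5-dihydroxy-4-methoxybenzoate; 2 3-chloro-3-methylbut-1-yne (two molecules are built in, one on each phenol)
Product: 3 methyl 4-methoxy-3,5-bis(2-methylbut-3-yn-2-yloxy)benzoate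
Conditions: 2 (3 equiv in total), CuCl2·2H2O (1 mol%), DBU (3.5 equiv), MeCN, 0 °C
Reagents that add atoms: 3-chloro-3-methylbut-1-yne (the second equivalent of 2, which etherifies the second phenol), CC(C)(Cl)C#C
Why: Copper-catalysed O-propargylation of phenols with a tertiary propargylic chloride (a Williamson-type etherification in which the phenoxide attacks the tertiary carbon of a copper-bound acetylide/allenylidene) is the standard entry to aryl 1,1-dimethylpropargyl ethers, and since the two hydroxyls of 1 are symmetry-related and acidified by the ester, exhaustive alkylation with two equivalents of 2 at 0 °C should need no differentiation and stays below the temperature of chromene-forming propargyl Claisen rearrangement.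

Step 2
Reactants: 3 methyl 4-methoxy-3,5-bis(2-methylbut-3-yn-2-yloxy)benzoate
Product: 4 [4-methoxy-3,5-bis(2-methylbut-3-yn-2-yloxy)phenyl]methanol
Conditions: i-Bu2AlH (3 equiv), CH2Cl2, −78 → 0 °C
Reagents that add atoms: none
Why: Complete hydride reduction of an aryl methyl ester to the benzylic alcohol is dependable, whereas halting at the aldehyde is not, and at low temperature the aryl ethers and the terminal alkynes (whose hydroalumination needs heating) should be left alone.

Step 3
Reactants: 4 [4-methoxy-3,5-bis(2-methylbut-3-yn-2-yloxy)phenyl]methanol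
Product: 5 4-methoxy-3,5-bis(2-methylbut-3-yn-2-yloxy)benzaldehyde
Conditions: activated MnO2 (excess), CH2Cl2, rt
Reagents that add atoms: none
Why: Heterogeneous MnO2 oxidation is selective for benzylic alcohols, stops at the aldehyde and is neutral, so the tertiary propargyl ethers should survive.

Step 4
Reactants: 5 4-methoxy-3,5-bis(2-methylbut-3-yn-2-yloxy)benzaldehyde
Product: 7 4-methoxy-3,5-bis(2-methylbut-3-yn-2-yloxy)phenol, via aryl formate 6 (not isolated)
Conditions: mCPBA, CH2Cl2, 0 °C → rt; aq. NaHCO3 wash; then K2CO3 (cat.), MeOH, 0 °C
Reagents that add atoms: meta-chloroperbenzoic acid (mCPBA), O=C(OO)c1cccc(Cl)c1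
Why: Baeyer–Villiger (Dakin-type) oxidation of an electron-rich benzaldehyde, in which the trioxygenated aryl group migrates in preference to hydrogen to give the formate, followed by mild methanolysis, swaps the former ester carbon for oxygen, while terminal alkynes react only sluggishly with the peracid.

Step 5
Reactants: 7 4-methoxy-3,5-bis(2-methylbut-3-yn-2-yloxy)phenol
Product: 8 2-methoxy-5-(methoxymethoxy)-1,3-bis(2-methylbut-3-yn-2-yloxy)benzene
Conditions: MOMCl, i-Pr2NEt, CH2Cl2, 0 °C → rt
Reagents that add atoms: chloromethyl methyl ether (MOMCl), COCCl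
Why: O-Alkylation of the phenol with MOMCl and a hindered amine is routine acetal protection, and MOM is chosen because it later directs ortho-lithiation and finally leaves under very mild acid.

Step 6
Reactants: 8 2-methoxy-5-(methoxymethoxy)-1,3-bis(2-methylbut-3-yn-2-yloxy)benzene
Product: 9 2-methoxy-5-(methoxymethoxy)-1,3-bis(2-methylbut-3-en-2-yloxy)benzene
Conditions: H2 (1 atm), Pd/CaCO3 poisoned with Pb(OAc)2, quinoline, EtOAc, rt; concentrate below 30 °C
Reagents that add atoms: none
Why: Lindlar semihydrogenation on lead-poisoned palladium with quinoline should add one equivalent of hydrogen to each terminal alkyne and stop at the vinyl stage without hydrogenolysis of the aryl C–O bonds, and the product is handled at or below room temperature because aryl 1,1-dimethylallyl ethers rearrange on heating.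

Step 7
Reactants: 9 2-methoxy-5-(methoxymethoxy)-1,3-bis(2-methylbut-3-en-2-yloxy)benzene; 10 3-phenylpropanal
Product: 12 rac-1-[3-methoxy-6-(methoxymethoxy)-2,4-bis(2-methylbut-3-en-2-yloxy)phenyl]-3-phenylpropan-1-ol, via aryllithium 11 (not isolated)
Conditions: s-BuLi, TMEDA, THF, −78 °C; then 10, −78 °C; then H2O
Reagents that add atoms: none
Why: Directed ortho-metalation should occur at either of the two symmetry-related ring C–H positions, each acidified by a MOM ether on one side and an ether oxygen on the other, the O–CMe2 carbons carry no hydrogen so α-deprotonation and Wittig-type shifts are excluded, −78 °C keeps the aryllithium from cyclising onto the adjacent vinyl group, and 1,2-addition to the aldehyde gives a carbinol whose new stereocentre is irrelevant because it is oxidised next.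

Step 8
Reactants: 12 rac-1-[3-methoxy-6-(methoxymethoxy)-2,4-bis(2-methylbut-3-en-2-yloxy)phenyl]-3-phenylpropan-1-ol
Product: 13 1-[3-methoxy-6-(methoxymethoxy)-2,4-bis(2-methylbut-3-en-2-yloxy)phenyl]-3-phenylpropan-1-one
Conditions: Dess–Martin periodinane, pyridine, CH2Cl2, 0 °C → rt
Reagents that add atoms: none
Why: Dess–Martin oxidation turns the hindered, electron-rich benzylic alcohol into the aryl ketone at or below room temperature under pyridine-buffered conditions that the acid- and heat-sensitive tertiary allyl ethers and the MOM acetal should tolerate.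

Step 9
Reactants: 13 1-[3-methoxy-6-(methoxymethoxy)-2,4-bis(2-methylbut-3-en-2-yloxy)phenyl]-3-phenylpropan-1-one
Product: 16 (6R)-5-hydroxy-6-methoxy-3-(methoxymethoxy)-4,6-bis(3-methylbut-2-enyl)-2-(3-phenylpropanoyl)cyclohexa-2,4-dien-1-one (O-MOM helihumulone), via dienol ether dienone 14 (not isolated), via triketone tautomer 15 (not isolated)
Conditions: Cu(OTf)2 (10 mol%), t-Bu-box bisoxazoline ligand (single enantiomer, 12 mol%), 4 Å MS, CH2Cl2, −40 °C; then 40 °C
Reagents that add atoms: none
Why: Proposed new method: the cationic divalent copper–bisoxazoline unit is expected to sit in a six-membered chelate between the ketone oxygen and the ether oxygen ortho to the acyl group, which weakens that O–CMe2 bond and lets the reverse-prenyl group migrate suprafacially through a chair transition state to the OMe-bearing ring carbon, breaking aromaticity and leaving a linear prenyl group in dienone 14; when the flask is warmed, the second ether, now an allyl dienol ether with the ring CH carbon as its only free terminus, undergoes an ordinary aliphatic Claisen shift (helped by the gem-dimethyl group) to triketone 15, which tautomerises to 16. The nearest known reaction types are enantioselective Claisen rearrangements of 1-substituted 2-naphthyl allyl ethers bearing a 3-carbonyl group, where a chiral Lewis acid held by the ether and carbonyl oxygens sends the allyl group to the substituted carbon, and the heat- or lanthanide-promoted O-to-C transfer of reverse-prenyl groups in aryl 1,1-dimethylallyl ethers; new here are the benzenoid ring, the tertiary ether, the oxygen-bearing terminus and the tandem second shift. No ring is closed, since two C–O bonds are exchanged for two C–C bonds on the pre-existing carbocycle. The (R) configuration at C6 comes solely from the ligand, whose tert-butyl groups cover one face of the copper-bound planar arene so that the prenyl terminus reaches the OMe carbon from the open face; the sp3 C4 of 15 is transient and vanishes on tautomerisation, and C6, carrying no hydrogen, is configurationally fixed thereafter. The catalysed shift to the OMe carbon must outrun every background sigmatropic event: at −40 °C the unactivated ethers should be inert, the ketone provides the bidentate handle and occupies the second ortho position (an allyl group placed there has no route to a stable product and returns), and the MOM cap on the other ortho oxygen leaves a single chelation site. A premature shift of the remote ether to the ring CH carbon would not be fatal, because the resulting prenylated phenol keeps the chelating ether–ketone pair and funnels into 16 through the same enantioselective event.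

Step 10
Reactants: 16 (6R)-5-hydroxy-6-methoxy-3-(methoxymethoxy)-4,6-bis(3-methylbut-2-enyl)-2-(3-phenylpropanoyl)cyclohexa-2,4-dien-1-one
Product: 17 helihumulone, (6R)-3,5-dihydroxy-6-methoxy-4,6-bis(3-methylbut-2-enyl)-2-(3-phenylpropanoyl)cyclohexa-2,4-dien-1-one
Conditions: HCl (cat.), MeOH, 0 °C
Reagents that add atoms: none
Why: Acid-catalysed transacetalisation to methanol should be fast because the MOM group of 16 sits on the enol oxygen of a β-triketone (a vinylogous ester acetal, far more labile than an aryl MOM ether), so dilute acid at 0 °C should release the enol without cyclising the prenyl groups onto neighbouring hydroxyls, and the quaternary C6 cannot epimerise.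

Compound list
1 | methyl 3,5-dihydroxy-4-methoxybenzoate | COC(=O)c1cc(O)c(OC)c(O)c1 | starting material
2 | 3-chloro-3-methylbut-1-yne | CC(C)(Cl)C#C | starting material
3 | methyl 4-methoxy-3,5-bis(2-methylbut-3-yn-2-yloxy)benzoate | COC(=O)c1cc(OC(C)(C)C#C)c(OC)c(OC(C)(C)C#C)c1 | intermediate
4 | [4-methoxy-3,5-bis(2-methylbut-3-yn-2-yloxy)phenyl]methanol | OCc1cc(OC(C)(C)C#C)c(OC)c(OC(C)(C)C#C)c1 | intermediate
5 | 4-methoxy-3,5-bis(2-methylbut-3-yn-2-yloxy)benzaldehyde | O=Cc1cc(OC(C)(C)C#C)c(OC)c(OC(C)(C)C#C)c1 | intermediate
6 | 4-methoxy-3,5-bis(2-methylbut-3-yn-2-yloxy)phenyl formate | O=COc1cc(OC(C)(C)C#C)c(OC)c(OC(C)(C)C#C)c1 | intermediate (not isolated)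
7 | 4-methoxy-3,5-bis(2-methylbut-3-yn-2-yloxy)phenol | Oc1cc(OC(C)(C)C#C)c(OC)c(OC(C)(C)C#C)c1 | intermediate
8 | 2-methoxy-5-(methoxymethoxy)-1,3-bis(2-methylbut-3-yn-2-yloxy)benzene | COCOc1cc(OC(C)(C)C#C)c(OC)c(OC(C)(C)C#C)c1 | intermediate
9 | 2-methoxy-5-(methoxymethoxy)-1,3-bis(2-methylbut-3-en-2-yloxy)benzene | COCOc1cc(OC(C)(C)C=C)c(OC)c(OC(C)(C)C=C)c1 | intermediate
10 | 3-phenylpropanal | O=CCCc1ccccc1 | starting material
11 | [3-methoxy-6-(methoxymethoxy)-2,4-bis(2-methylbut-3-en-2-yloxy)phenyl]lithium | [Li]c1c(OCOC)cc(OC(C)(C)C=C)c(OC)c1OC(C)(C)C=C | intermediate (not isolated)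
12 | rac-1-[3-methoxy-6-(methoxymethoxy)-2,4-bis(2-methylbut-3-en-2-yloxy)phenyl]-3-phenylpropan-1-ol | COc1c(OC(C)(C)C=C)c(C(O)CCc2ccccc2)c(OCOC)cc1OC(C)(C)C=C | intermediate
13 | 1-[3-methoxy-6-(methoxymethoxy)-2,4-bis(2-methylbut-3-en-2-yloxy)phenyl]-3-phenylpropan-1-one | COc1c(OC(C)(C)C=C)c(C(=O)CCc2ccccc2)c(OCOC)cc1OC(C)(C)C=C | intermediate
14 | (6R)-6-methoxy-3-(methoxymethoxy)-6-(3-methylbut-2-enyl)-5-(2-methylbut-3-en-2-yloxy)-2-(3-phenylpropanoyl)cyclohexa-2,4-dien-1-one | CO[C@@]1(CC=C(C)C)C(=O)C(C(=O)CCc2ccccc2)=C(OCOC)C=C1OC(C)(C)C=C | intermediate (not isolated)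
15 | (6R)-6-methoxy-3-(methoxymethoxy)-4,6-bis(3-methylbut-2-enyl)-2-(3-phenylpropanoyl)cyclohex-2-ene-1,5-dione, C4 epimer mixture | CO[C@@]1(CC=C(C)C)C(=O)C(C(=O)CCc2ccccc2)=C(OCOC)C(CC=C(C)C)C1=O | intermediate (not isolated)
16 | (6R)-5-hydroxy-6-methoxy-3-(methoxymethoxy)-4,6-bis(3-methylbut-2-enyl)-2-(3-phenylpropanoyl)cyclohexa-2,4-dien-1-one (O-MOM helihumulone) | CO[C@@]1(CC=C(C)C)C(=O)C(C(=O)CCc2ccccc2)=C(OCOC)C(CC=C(C)C)=C1O | intermediate
17 | helihumulone, (6R)-3,5-dihydroxy-6-methoxy-4,6-bis(3-methylbut-2-enyl)-2-(3-phenylpropanoyl)cyclohexa-2,4-dien-1-one | CO[C@@]1(CC=C(C)C)C(=O)C(C(=O)CCc2ccccc2)=C(O)C(CC=C(C)C)=C1O | target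

Total step count: 10. Longest linear sequence: 10 steps (1 to 17); 2 and 10 are bought, and 2 enters twice in step 1.

Steps most likely to fail

Step 9. The Lewis acid may ionise the tertiary allyl ether instead of promoting a concerted shift, which would cause loss of the prenyl group or non-stereospecific recombination. Facial control may be poor because the substrate class is new to this catalysis. The β-dicarbonyl product may hold the catalyst and stall turnover. During the warm stage, Cope migration of the C6 prenyl group to C4 may compete, which would rearomatise the ring and destroy the stereocentre. The fallback uses only the classical thermal Claisen rearrangement of aryl 1,1-dimethylallyl ethers; it sets out from 13 and comes back at 16. Heating 13 without catalyst in toluene at about 90 °C should first move the remote ether to the free ring CH carbon in the usual aromatic sense, which after tautomerisation gives, without isolation, 1-[4-hydroxy-3-methoxy-6-(methoxymethoxy)-5-(3-methylbut-2-enyl)-2-(2-methylbut-3-en-2-yloxy)phenyl]-3-phenylpropan-1-one F1. In the same flask the ether beside the acyl group then moves to the OMe carbon, the only terminus from which the product can settle as a stable enolised triketone. This gives racemic O-MOM helihumulone F2. Preparative HPLC on a polysaccharide-based chiral stationary phase then separates the (R)-enantiomer, which is 16, from (S)-O-MOM helihumulone F3, which is discarded.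

Step 7. Lithiation may be incomplete at −78 °C. On warming, the aryllithium may cyclise onto the neighbouring vinyl group by intramolecular carbolithiation, and the hindered aryllithium may deprotonate the enolisable aldehyde instead of adding to it. The fallback replaces deprotonation by halogenation and a less basic arylmetal; it sets out from 9 and comes back at 12. Ring bromination of 9 with NBS (MeCN, −20 °C) should give 2-bromo-4-methoxy-1-(methoxymethoxy)-3,5-bis(2-methylbut-3-en-2-yloxy)benzene F4. The tetra-oxygenated arene should react far faster than the monosubstituted alkenes, and the two CH positions are equivalent. Bromine–magnesium exchange with i-PrMgCl·LiCl (THF, 0 °C, assisted by the two ortho oxygens) should give [3-methoxy-6-(methoxymethoxy)-2,4-bis(2-methylbut-3-en-2-yloxy)phenyl]magnesium chloride F5. This species does not add to unactivated alkenes and is much less prone to proton transfer, and its addition to 3-phenylpropanal 10 followed by aqueous quench gives 12.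

Step 6. Hydrogen uptake may run past the alkene stage to saturated tert-pentyl ethers, or stop short at one alkyne, and the thermal lability of the product limits purification. The fallback avoids the alkyne stage altogether; it sets out from 1 and comes back at 9. Zerovalent-palladium-catalysed O-allylation of both phenols of 1 with two equivalents of tert-butyl 2-methylbut-3-en-2-yl carbonate (Pd(PPh3)4, THF, 0 °C; kinetic attack of the phenoxide at the more substituted allyl terminus) should give methyl 4-methoxy-3,5-bis(2-methylbut-3-en-2-yloxy)benzoate F6. The operations of steps 2 to 5 are then repeated in the alkene series, all at or below room temperature. Reduction with i-Bu2AlH should give [4-methoxy-3,5-bis(2-methylbut-3-en-2-yloxy)phenyl]methanol F7, and MnO2 oxidation should then give 4-methoxy-3,5-bis(2-methylbut-3-en-2-yloxy)benzaldehyde F8. Treatment with mCPBA at 0 °C should give 4-methoxy-3,5-bis(2-methylbut-3-en-2-yloxy)phenyl formate F9, since the monosubstituted, oxygen-deactivated alkenes should epoxidise far more slowly than the electron-rich aldehyde undergoes Baeyer–Villiger oxidation. Catalytic K2CO3 in MeOH should then give 4-methoxy-3,5-bis(2-methylbut-3-en-2-yloxy)phenol F10, and MOMCl with i-Pr2NEt converts this phenol into 9.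

Further compounds
F1 | step 9 | 1-[4-hydroxy-3-methoxy-6-(methoxymethoxy)-5-(3-methylbut-2-enyl)-2-(2-methylbut-3-en-2-yloxy)phenyl]-3-phenylpropan-1-one | COc1c(OC(C)(C)C=C)c(C(=O)CCc2ccccc2)c(OCOC)c(CC=C(C)C)c1O
F2 | step 9 | racemic O-MOM helihumulone | COC1(CC=C(C)C)C(=O)C(C(=O)CCc2ccccc2)=C(OCOC)C(CC=C(C)C)=C1O
F3 | step 9 | (S)-O-MOM helihumulone | CO[C@]1(CC=C(C)C)C(=O)C(C(=O)CCc2ccccc2)=C(OCOC)C(CC=C(C)C)=C1O
F4 | step 7 | 2-bromo-4-methoxy-1-(methoxymethoxy)-3,5-bis(2-methylbut-3-en-2-yloxy)benzene | COCOc1cc(OC(C)(C)C=C)c(OC)c(OC(C)(C)C=C)c1Br
F5 | step 7 | [3-methoxy-6-(methoxymethoxy)-2,4-bis(2-methylbut-3-en-2-yloxy)phenyl]magnesium chloride | Cl[Mg]c1c(OCOC)cc(OC(C)(C)C=C)c(OC)c1OC(C)(C)C=C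
F6 | step 6 | methyl 4-methoxy-3,5-bis(2-methylbut-3-en-2-yloxy)benzoate | COC(=O)c1cc(OC(C)(C)C=C)c(OC)c(OC(C)(C)C=C)c1
F7 | step 6 | [4-methoxy-3,5-bis(2-methylbut-3-en-2-yloxy)phenyl]methanol | OCc1cc(OC(C)(C)C=C)c(OC)c(OC(C)(C)C=C)c1
F8 | step 6 | 4-methoxy-3,5-bis(2-methylbut-3-en-2-yloxy)benzaldehyde | O=Cc1cc(OC(C)(C)C=C)c(OC)c(OC(C)(C)C=C)c1
F9 | step 6 | 4-methoxy-3,5-bis(2-methylbut-3-en-2-yloxy)phenyl formate | O=COc1cc(OC(C)(C)C=C)c(OC)c(OC(C)(C)C=C)c1
F10 | step 6 | 4-methoxy-3,5-bis(2-methylbut-3-en-2-yloxy)phenol | Oc1cc(OC(C)(C)C=C)c(OC)c(OC(C)(C)C=C)c1
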